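The target is cut at its methylene bridge into the ethyl methyl 4-hydroxy-2-pyrone (ring B) and an acylphloroglucinol methyl ether (ring A). Ring A is not acylated but built with its ketone in place: its three alternate oxygen-bearing carbons and the acyl-bearing carbon are read as a folded tetraketide, namely C2 to C6 of a second 4-hydroxy-2-pyrone plus the methylene carbon on C6, which already carries the (R)-2-methylbutanoyl carbonyl. In one operation methoxide opens the lactone and a Claisen closure joins that methylene carbon to the former C2, giving the 2,4,6-trihydroxyphenyl ketone with the stereocentre untouched. The precursor is 4-hydroxy-6-[(3R)-3-methyl-2-oxopentyl]-2-pyrone.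

Key step: step 3

Assumption: (R)-2-methylbutanoic acid is bought in high enantiomeric purity, and all pyrones are drawn as their 4-hydroxy-2-pyrone tautomers.

Step 1
Reactants: 1 (2R)-2-methylbutanoic acid
Product: 3 (2R)-N-methoxy-N,2-dimethylbutanamide, via acyl imidazole 2 (not isolated)
Conditions: 1,1'-carbonyldiimidazole, CH2Cl2, 0 °C to rt; then MeNH(OMe)·HCl, rt
Reagents that add atoms: N,O-dimethylhydroxylamine hydrochloride, CNOC.Cl
Why: Weinreb amide formation through the acyl imidazole runs near neutrality and avoids ketene formation, so the alpha stereocentre of the acid should be carried through unchanged.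

Step 2
Reactants: 4 4-hydroxy-6-methyl-2H-pyran-2-one; 3 (2R)-N-methoxy-N,2-dimethylbutanamide
Product: 7 4-hydroxy-6-[(3R)-3-methyl-2-oxopentyl]-2H-pyran-2-one, via dilithium pyrone dianion 5 (not isolated), via lithium tetrahedral adduct 6 (not isolated)
Conditions: 4 (1.5 equiv), LiN(i-Pr)2 (3.0 equiv), THF/DMPU, −78 to −30 °C; then 3 (1.0 equiv), −78 to −20 °C; then 1 M HCl
Reagents that add atoms: none
Why: C-acylation of a dianion at its last-formed and most nucleophilic carbanion (the 6-methyl carbon) by a Weinreb amide should give a chelated tetrahedral adduct that releases the ketone only on acidic quench, so there is no second addition and the ketone alpha stereocentre never meets base.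

Step 3
Reactants: 7 4-hydroxy-6-[(3R)-3-methyl-2-oxopentyl]-2H-pyran-2-one
Product: 9 (2R)-2-methyl-1-(2,4,6-trihydroxyphenyl)butan-1-one, via triketo methyl ester 8 (not isolated)
Conditions: Mg(OMe)2 (5 equiv), MeOH, reflux, N2; then 1 M HCl, 0 °C
Reagents that add atoms: none
Why: Methoxide adds to the lactone carbonyl (pyrone C2) and the C2–O1 bond breaks, giving the magnesium-chelated methyl 3,5,7-trioxo ester 8, in which the carbanion on the former side-chain methylene (chain C6, between the 5- and 7-carbonyls) attacks the ester carbonyl (chain C1), expels methoxide and leaves a cyclic triketone that enolises to the arene. The closest known reaction type is the biomimetic Claisen (Dieckmann-type) cyclisation of 3,5,7-triketo esters and of 6-(2-oxoalkyl)-4-hydroxy-2-pyrones to acylphloroglucinols under Mg(OMe)2. Ring A closes in a 6-exo-trig acyl substitution, the single new C–C bond lying between the acyl-bearing carbon and a hydroxyl-bearing carbon. No stereocentre is formed, and the existing one is protected because its only activating carbonyl (chain C7) is held as the chelated 5,7-diketonate, so base removes protons only from the doubly activated methylenes. The selectivity needed is Claisen closure over aldol closure of chain C2 onto the C7 ketone, and it is secured by the alpha-branched sec-butyl group that shields this ketone, by anhydrous methanol that keeps C1 an electrophilic methyl ester and not an inert carboxylate, and by magnesium chelation that holds the chain folded.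

Step 4
Reactants: 9 (2R)-2-methyl-1-(2,4,6-trihydroxyphenyl)butan-1-one
Product: 10 (2R)-1-(2,6-dihydroxy-4-methoxyphenyl)-2-methylbutan-1-one
Conditions: Me2SO4 (1.0 equiv), K2CO3 (1.1 equiv), acetone, 0 °C to rt
Reagents that add atoms: dimethyl sulfate, COS(=O)(=O)OC
Why: Williamson-type O-methylation with one equivalent of electrophile should go to the para hydroxyl, which is the most acidic and the least hindered, while the two ortho hydroxyls are flanked by the acyl group and engaged with its carbonyl.

Step 5
Reactants: 11 pentan-3-one
Product: 12 (2Z)-3-(trimethylsilyloxy)pent-2-ene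
Conditions: TMSOTf, Et3N, Et2O, 0 °C to rt
Reagents that add atoms: trimethylsilyl trifluoromethanesulfonate, C[Si](C)(C)OS(=O)(=O)C(F)(F)F
Why: Silyl enol ether formation by soft enolisation of a symmetrical ketone can give only one regioisomer, and the double-bond geometry is irrelevant because that carbon becomes a ring sp2 carbon in the next step.

Step 6
Reactants: 12 (2Z)-3-(trimethylsilyloxy)pent-2-ene; 13 propanedioyl dichloride
Product: 15 6-ethyl-4-hydroxy-5-methyl-2H-pyran-2-one, via diketo acid chloride 14 (not isolated)
Conditions: Et2O, −78 °C to rt
Reagents that add atoms: none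
Why: C-acylation of the silyl enol ether by the diacid chloride followed by lactonisation of the enolised diketone onto the second acid chloride is an established 4-hydroxy-2-pyrone synthesis and should give the 5,6-disubstituted ring directly.

Step 7
Reactants: 15 6-ethyl-4-hydroxy-5-methyl-2H-pyran-2-one
Product: 16 3-[(dimethylamino)methyl]-6-ethyl-4-hydroxy-5-methyl-2H-pyran-2-one hydroiodide
Conditions: dimethylmethylideneammonium iodide (Eschenmoser's salt, 1.05 equiv), CH2Cl2/MeCN, rt; Et2O trituration
Reagents that add atoms: dimethylmethylideneammonium iodide, C=[N+](C)C.[I-]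
Why: Mannich reaction at the enolic C3, the only nucleophilic carbon of the 4-hydroxy-2-pyrone, with the preformed iminium salt should stop after one aminomethylation because the product is collected as its hydroiodide and cannot eliminate without base.

Step 8
Reactants: 10 (2R)-1-(2,6-dihydroxy-4-methoxyphenyl)-2-methylbutan-1-one; 16 3-[(dimethylamino)methyl]-6-ethyl-4-hydroxy-5-methyl-2H-pyran-2-one hydroiodide
Product: 18 3-({2,4-dihydroxy-6-methoxy-3-[(2R)-2-methylbutanoyl]phenyl}methyl)-6-ethyl-4-hydroxy-5-methyl-2H-pyran-2-one, via methylidene pyrandione 17 (not isolated)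
Conditions: NaOAc (1.2 equiv), MeCN, 60 °C, 16 added in portions; then dilute HCl
Reagents that add atoms: none
Why: Retro-Mannich loss of dimethylamine from the freed Mannich base gives the 3-methylidene pyrandione, a strong Michael acceptor that should be attacked by one of the two equivalent free ring carbons of the phenol in a Michael-type Friedel–Crafts alkylation, after which both rings re-enolise and the remote stereocentre is not involved.

Compound list
1 | (2R)-2-methylbutanoic acid | OC(=O)[C@H](C)CC | starting material
2 | (2R)-1-(1H-imidazol-1-yl)-2-methylbutan-1-one | O=C([C@H](C)CC)n1ccnc1 | intermediate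
3 | (2R)-N-methoxy-N,2-dimethylbutanamide | CON(C)C(=O)[C@H](C)CC | intermediate
4 | 4-hydroxy-6-methyl-2H-pyran-2-one | Cc1cc(O)cc(=O)o1 | starting material
5 | dilithium salt of the 4-oxido-6-methylide dianion of 4 | [Li+].[Li+].[CH2-]c1cc([O-])cc(=O)o1 | intermediate
6 | dilithium salt of the tetrahedral adduct of 5 and 3 (both epimers at the aminal carbon, (R) at the methyl-bearing carbon) | [Li+].[Li+].CON(C)C([O-])(Cc1cc([O-])cc(=O)o1)[C@H](C)CC | intermediate
7 | 4-hydroxy-6-[(3R)-3-methyl-2-oxopentyl]-2H-pyran-2-one | O=C(Cc1cc(O)cc(=O)o1)[C@H](C)CC | intermediate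
8 | methyl (8R)-8-methyl-3,5,7-trioxodecanoate (present as its magnesium chelate) | COC(=O)CC(=O)CC(=O)CC(=O)[C@H](C)CC | intermediate
9 | (2R)-2-methyl-1-(2,4,6-trihydroxyphenyl)butan-1-one | O=C([C@H](C)CC)c1c(O)cc(O)cc1O | intermediate
10 | (2R)-1-(2,6-dihydroxy-4-methoxyphenyl)-2-methylbutan-1-one | O=C([C@H](C)CC)c1c(O)cc(OC)cc1O | intermediate
11 | pentan-3-one | CCC(=O)CC | starting material
12 | (2Z)-3-(trimethylsilyloxy)pent-2-ene (the E isomer serves equally) | C/C=C(/CC)O[Si](C)(C)C | intermediate
13 | propanedioyl dichloride (malonyl dichloride) | O=C(Cl)CC(=O)Cl | starting material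
14 | 4-methyl-3,5-dioxoheptanoyl chloride (racemic at C4, centre lost on ring closure) | CCC(=O)C(C)C(=O)CC(=O)Cl | intermediate
15 | 6-ethyl-4-hydroxy-5-methyl-2H-pyran-2-one | CCc1oc(=O)cc(O)c1C | intermediate
16 | 3-[(dimethylamino)methyl]-6-ethyl-4-hydroxy-5-methyl-2H-pyran-2-one hydroiodide | CCc1oc(=O)c(C[NH+](C)C)c(O)c1C.[I-] | intermediate
17 | 6-ethyl-5-methyl-3-methylidene-2H-pyran-2,4(3H)-dione | CCC1=C(C)C(=O)C(=C)C(=O)O1 | intermediate
18 | 3-({2,4-dihydroxy-6-methoxy-3-[(2R)-2-methylbutanoyl]phenyl}methyl)-6-ethyl-4-hydroxy-5-methyl-2H-pyran-2-one | CCc1oc(=O)c(Cc2c(OC)cc(O)c(C(=O)[C@H](C)CC)c2O)c(O)c1C | target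

Total step count: 8. Longest linear sequence: 5 steps (steps 1, 2, 3, 4 and 8); the pyrone branch (steps 5, 6 and 7) joins at step 8.

Steps most likely to fail

Step 3. Ring opening may stall at the multiply deprotonated pyrone, aldol closure onto the side-chain ketone may compete with the Claisen closure, and prolonged heating in base may slowly epimerise the alpha carbon. The fallback gives up the ring construction and acylates a preformed arene. It sets out from 1, which is converted with oxalyl chloride and catalytic DMF in CH2Cl2 into (2R)-2-methylbutanoyl chloride F1. Friedel–Crafts C-acylation of commercial benzene-1,3,5-triol with F1 and AlCl3 in CH2Cl2/nitromethane at 0 °C then comes back to the route at 9. The symmetry of the triol leaves no regiochemical question, but the Lewis acid may erode the stereocentre, which is why this path is held in reserve.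

Step 4. Methylation may run on to the dimethyl ether or may take place at an ortho hydroxyl, and separation of the isomeric ethers may be tedious. The fallback fixes the methyl ether before the arene exists. It sets out from 4, which is O-methylated (Me2SO4, K2CO3, acetone) to 4-methoxy-6-methyl-2H-pyran-2-one F2. Deprotonation of the 6-methyl group of F2 with LiN(i-Pr)2 in THF/DMPU at −78 °C and acylation with amide 3 should give 4-methoxy-6-[(3R)-3-methyl-2-oxopentyl]-2H-pyran-2-one F3. The Mg(OMe)2 ring transformation of F3 places the methoxy-bearing carbon (pyrone C4) para to the ketone and comes back to the route at 10, so no phenol has to be differentiated.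

Step 2. The poorly soluble dianion may add only slowly to the branched amide, and proton transfer from the amide alpha carbon to the dianion may erode the enantiomeric purity. The fallback builds the pyrone ring after the side chain instead of acylating a preformed pyrone, and it sets out from 3. Commercial 2,2,6-trimethyl-4H-1,3-dioxin-4-one is C-acetylated through its lithium dienolate (LiN(SiMe3)2, THF, −78 °C, then acetyl chloride) to 2,2-dimethyl-6-(2-oxopropyl)-4H-1,3-dioxin-4-one F4. The dianion of F4 (LiN(i-Pr)2, 2 equiv, THF, −78 °C) is acylated at its terminal methyl carbon with 3 to give 2,2-dimethyl-6-[(5R)-5-methyl-2,4-dioxoheptyl]-4H-1,3-dioxin-4-one F5. Heating F5 in toluene at 110 °C expels acetone, and the acylketene is captured by the enol oxygen of the delta ketone to close the 4-hydroxy-2-pyrone, which comes back to the route at 7.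

Further compounds
F1 | step 3 | (2R)-2-methylbutanoyl chloride | O=C(Cl)[C@H](C)CC
F2 | step 4 | 4-methoxy-6-methyl-2H-pyran-2-one | COc1cc(C)oc(=O)c1
F3 | step 4 | 4-methoxy-6-[(3R)-3-methyl-2-oxopentyl]-2H-pyran-2-one | O=C(Cc1cc(OC)cc(=O)o1)[C@H](C)CC
F4 | step 2 | 2,2-dimethyl-6-(2-oxopropyl)-4H-1,3-dioxin-4-one | CC(=O)CC1=CC(=O)OC(C)(C)O1
F5 | step 2 | 2,2-dimethyl-6-[(5R)-5-methyl-2,4-dioxoheptyl]-4H-1,3-dioxin-4-one | O=C(CC(=O)CC1=CC(=O)OC(C)(C)O1)[C@H](C)CC
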